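**Strategy.** The isoflavone is cut at the C3–C4 bond of ring C. C4, the carbonyl carbon bonded to ring A, is traced back to a salicylaldehyde carbon. C3, which carries ring B, is traced back to the carbonyl carbon of an aryl ketone hung on the phenol oxygen (future O1) by one methylene (future C2). A carbene-catalysed intramolecular crossed benzoin reaction joins C4 to C3 and closes ring C in one operation, giving a 3-aryl-3-hydroxychroman-4-one one dehydration short of the chromone. The precursor is a bis(methoxymethyl)-protected phloroglucinaldehyde O-alkylated with the bromomethyl ketone of the 8-oxygenated 2,2-dimethylchromene (ring B).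

Key step: step 7

Remark: compound 11 is planned as a racemate, since its only stereocentre (C3) becomes sp2 in step 8; the target has no stereocentre.

**Step 1**
Reactants: 1 3,4-dihydroxyacetophenone; 2 3-chloro-3-methylbut-1-yne
Product: 3 1-[3-hydroxy-4-(2-methylbut-3-yn-2-yloxy)phenyl]ethan-1-one
Conditions: K2CO3 (1.1 equiv), KI (10 mol%), CuI (5 mol%), acetone, 50 °C
Reagents that add atoms: none
Why: Copper-assisted Williamson-type O-alkylation with a tertiary propargylic chloride; with one equivalent of carbonate the phenoxide forms at the more acidic 4-hydroxyl (para to the acetyl group), so the ether should be placed on O4 and the 3-hydroxyl should stay free.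

**Step 2**
Reactants: 3 1-[3-hydroxy-4-(2-methylbut-3-yn-2-yloxy)phenyl]ethan-1-one
Product: 4 1-(8-hydroxy-2,2-dimethyl-2H-chromen-6-yl)ethan-1-one
Conditions: PhNEt2, 180 °C
Reagents that add atoms: none
Why: Aromatic propargyl Claisen rearrangement to the only free ortho position (C5 of the acetophenone), followed by 1,5-hydrogen shift and oxa-6π electrocyclisation, is the standard entry to 2,2-dimethyl-2H-chromenes and places the acetyl group at C6 and the hydroxyl at C8.

**Step 3**
Reactants: 4 1-(8-hydroxy-2,2-dimethyl-2H-chromen-6-yl)ethan-1-one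
Product: 5 1-[8-(methoxymethoxy)-2,2-dimethyl-2H-chromen-6-yl]ethan-1-one
Conditions: MOMCl, iPr2NEt, CH2Cl2, 0 °C to rt
Reagents that add atoms: chloromethyl methyl ether, COCCl
Why: Standard methoxymethyl ether formation (O-alkylation of a phenol with an α-chloro ether under amine base), which should leave the ketone and the chromene alkene untouched.

**Step 4**
Reactants: 5 1-[8-(methoxymethoxy)-2,2-dimethyl-2H-chromen-6-yl]ethan-1-one
Product: 7 2-bromo-1-[8-(methoxymethoxy)-2,2-dimethyl-2H-chromen-6-yl]ethan-1-one, via silyl enol ether 6 (not isolated)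
Conditions: LiN(SiMe3)2, Me3SiCl, THF, −78 °C; then NBS, THF, −78 to 0 °C
Reagents that add atoms: N-bromosuccinimide, O=C1CCC(=O)N1Br; chlorotrimethylsilane, C[Si](C)(C)Cl (its silyl group stays in 6 only)
Why: Kinetic enolisation of the methyl ketone (its only enolisable side) with silyl trapping, then electrophilic α-bromination of the silyl enol ether, which is far more nucleophilic than the chromene alkene or the arene and releases no HBr that could cleave the acetal ether; direct bromination of the ketone is avoided for that reason.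

**Step 5**
Reactants: 8 2,4,6-trihydroxybenzaldehyde
Product: 9 2-hydroxy-4,6-bis(methoxymethoxy)benzaldehyde
Conditions: MOMCl (2.2 equiv), iPr2NEt (2.5 equiv), CH2Cl2, 0 °C
Reagents that add atoms: chloromethyl methyl ether, COCCl
Why: Selective methoxymethyl ether formation: the 4-hydroxyl and one ortho hydroxyl react, while the remaining ortho hydroxyl, hydrogen-bonded to the aldehyde, is the least nucleophilic and should stay free.

**Step 6**
Reactants: 7 2-bromo-1-[8-(methoxymethoxy)-2,2-dimethyl-2H-chromen-6-yl]ethan-1-one; 9 2-hydroxy-4,6-bis(methoxymethoxy)benzaldehyde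
Product: 10 2,4-bis(methoxymethoxy)-6-{2-[8-(methoxymethoxy)-2,2-dimethyl-2H-chromen-6-yl]-2-oxoethoxy}benzaldehyde
Conditions: K2CO3 (1.2 equiv), acetone, rt
Reagents that add atoms: none
Why: Williamson ether synthesis: the phenoxide displaces bromide from the highly reactive α-bromo ketone by SN2 at room temperature, mild enough that the aldol cyclisation to a benzofuran, which needs heat or stronger base, should not set in.

**Step 7**
Reactants: 10 2,4-bis(methoxymethoxy)-6-{2-[8-(methoxymethoxy)-2,2-dimethyl-2H-chromen-6-yl]-2-oxoethoxy}benzaldehyde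
Product: 11 3-hydroxy-5,7-bis(methoxymethoxy)-3-[8-(methoxymethoxy)-2,2-dimethyl-2H-chromen-6-yl]chroman-4-one (racemic)
Conditions: 2-(pentafluorophenyl)-6,7-dihydro-5H-pyrrolo[2,1-c][1,2,4]triazol-2-ium tetrafluoroborate (15 mol%), Et3N (15 mol%), toluene, rt, Ar
Reagents that add atoms: none
Why: The carbene released from the triazolium salt by Et3N adds to the aldehyde carbon and a proton shift gives the enaminol (acyl anion equivalent), whose nucleophilic carbon attacks the tethered aryl ketone; proton transfer and loss of the carbene then deliver the tertiary α-hydroxy ketone, so the aldehyde carbon ends as C4 and the ketone carbon as C3 with ring B already in place. The closest known reaction type is the carbene-catalysed intramolecular crossed aldehyde–ketone benzoin cyclisation of 2-(2-oxoalkoxy)benzaldehydes to 3-hydroxychroman-4-ones. Ring C closes in a 6-exo-trig mode. The C3 stereocentre is formed without control (achiral catalyst, racemate), which is acceptable because step 8 erases it. The step needs C–C bond formation to win over base-mediated aldol condensation of the O–CH2–CO unit onto the aldehyde (benzofuran formation) and over intermolecular homo-benzoin; a weak amine base in substoichiometric amount, a non-polar solvent and the six-membered intramolecular trajectory should secure this. The carbene selects the aldehyde over the ketone because only the aldehyde adduct can tautomerise to the enaminol.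

**Step 8**
Reactants: 11 3-hydroxy-5,7-bis(methoxymethoxy)-3-[8-(methoxymethoxy)-2,2-dimethyl-2H-chromen-6-yl]chroman-4-one
Product: 12 5,7-bis(methoxymethoxy)-3-[8-(methoxymethoxy)-2,2-dimethyl-2H-chromen-6-yl]-4H-chromen-4-one
Conditions: SOCl2, pyridine, CH2Cl2, 0 °C to rt
Reagents that add atoms: none
Why: Dehydration of a tertiary alcohol through its chlorosulfite with pyridine-induced elimination (E2, or E1 helped by the para oxygen of ring B); only the C2 hydrogens are available and the product is the conjugated chromone, while excess pyridine buffers the HCl so that the acetal ethers should survive.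

**Step 9**
Reactants: 12 5,7-bis(methoxymethoxy)-3-[8-(methoxymethoxy)-2,2-dimethyl-2H-chromen-6-yl]-4H-chromen-4-one
Product: 13 semilicoisoflavone B, 5,7-dihydroxy-3-(8-hydroxy-2,2-dimethyl-2H-chromen-6-yl)-4H-chromen-4-one
Conditions: HCl (aq, 3 M), MeOH, 50 °C
Reagents that add atoms: none
Why: Acid-catalysed acetal cleavage (transacetalisation of the three methoxymethyl ethers to methanol), run in dilute acid at moderate temperature so that the 2,2-dimethylchromene alkene should not be protonated.

**Compound list**

1 | 3,4-dihydroxyacetophenone | CC(=O)c1ccc(O)c(O)c1 | starting material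
2 | 3-chloro-3-methylbut-1-yne | CC(C)(Cl)C#C | starting material
3 | 1-[3-hydroxy-4-(2-methylbut-3-yn-2-yloxy)phenyl]ethan-1-one | CC(=O)c1ccc(OC(C)(C)C#C)c(O)c1 | intermediate
4 | 1-(8-hydroxy-2,2-dimethyl-2H-chromen-6-yl)ethan-1-one | CC(=O)c1cc(O)c2OC(C)(C)C=Cc2c1 | intermediate
5 | 1-[8-(methoxymethoxy)-2,2-dimethyl-2H-chromen-6-yl]ethan-1-one | CC(=O)c1cc(OCOC)c2OC(C)(C)C=Cc2c1 | intermediate
6 | trimethyl({1-[8-(methoxymethoxy)-2,2-dimethyl-2H-chromen-6-yl]ethenyl}oxy)silane (silyl enol ether, not isolated) | C=C(O[Si](C)(C)C)c1cc(OCOC)c2OC(C)(C)C=Cc2c1 | intermediate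
7 | 2-bromo-1-[8-(methoxymethoxy)-2,2-dimethyl-2H-chromen-6-yl]ethan-1-one | BrCC(=O)c1cc(OCOC)c2OC(C)(C)C=Cc2c1 | intermediate
8 | 2,4,6-trihydroxybenzaldehyde | O=Cc1c(O)cc(O)cc1O | starting material
9 | 2-hydroxy-4,6-bis(methoxymethoxy)benzaldehyde | O=Cc1c(O)cc(OCOC)cc1OCOC | intermediate
10 | 2,4-bis(methoxymethoxy)-6-{2-[8-(methoxymethoxy)-2,2-dimethyl-2H-chromen-6-yl]-2-oxoethoxy}benzaldehyde | O=Cc1c(OCOC)cc(OCOC)cc1OCC(=O)c1cc(OCOC)c2OC(C)(C)C=Cc2c1 | intermediate
11 | 3-hydroxy-5,7-bis(methoxymethoxy)-3-[8-(methoxymethoxy)-2,2-dimethyl-2H-chromen-6-yl]chroman-4-one (racemic; one enantiomer drawn) | COCOc1cc(OCOC)c2c(c1)OC[C@@](O)(c1cc(OCOC)c3OC(C)(C)C=Cc3c1)C2=O | intermediate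
12 | 5,7-bis(methoxymethoxy)-3-[8-(methoxymethoxy)-2,2-dimethyl-2H-chromen-6-yl]-4H-chromen-4-one | CC1(C)C=Cc2cc(-c3coc4cc(OCOC)cc(OCOC)c4c3=O)cc(OCOC)c2O1 | intermediate
13 | semilicoisoflavone B, 5,7-dihydroxy-3-(8-hydroxy-2,2-dimethyl-2H-chromen-6-yl)-4H-chromen-4-one | CC1(C)C=Cc2cc(-c3coc4cc(O)cc(O)c4c3=O)cc(O)c2O1 | target

**Step count.** Total: 9 steps. Longest linear sequence: 8 steps (steps 1–4 and 6–9, from 1 to 13); step 5 is the one-step side branch.

**Steps most likely to fail**

1. Step 7. The carbene may add only slowly to an aldehyde flanked by two ortho oxygen substituents on an electron-rich ring. Enolisation of the O–CH2–CO unit, aldol addition to the aldehyde and dehydration (cyclisation to a benzofuran) could then consume the substrate. The fallback forms the same C3–C4 bond with normal polarity instead of umpolung; it sets out from ketone 5 and phenol 9 and rejoins the route at chromone 12.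
   - Ketone 5 would be condensed with 2,4,6-triisopropylbenzenesulfonohydrazide (MeOH, rt) to the sulfonyl hydrazone F1.
   - n-BuLi (2 equiv, THF, −78 to 0 °C; Shapiro reaction) should convert F1, with loss of sulfinate and nitrogen, into the α-arylvinyllithium F2, whose carbanion carbon is the future C3.
   - Addition of F2 at −78 °C to the lithium phenoxide of aldehyde 9 (preformed with LiN(SiMe3)2) should give the allylic benzylic alcohol F3.
   - MnO2 (CH2Cl2, rt) should oxidise F3 to the 2-hydroxyaryl α-aryl vinyl ketone F4.
   - K2CO3 in acetone should close ring C by 6-endo-trig oxa-Michael addition of the phenoxide (O1 to C2), giving the isoflavanone F5.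
   - Dehydrogenation with 2,3-dichloro-5,6-dicyano-1,4-benzoquinone (DDQ; 1,4-dioxane, 90 °C) would then give chromone 12.

2. Step 8. Ionisation at C3 may end in chloride capture or a 1,2-shift (α-ketol-type rearrangement) instead of loss of a C2 hydrogen, and HCl not trapped by pyridine may start to cleave the acetal ethers. The fallback removes the C3 oxygen reductively and restores the unsaturation by dehydrogenation; it sets out from 11 and returns at 12.
   - Acetylation (Ac2O, 4-(dimethylamino)pyridine, Et3N, CH2Cl2) would give the tertiary acetate F6.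
   - SmI2 (THF/MeOH, −78 °C) should cleave the α-acyloxy ketone C–O bond to the samarium enolate, which on protonation gives the isoflavanone F5 (the compound also met in the fallback for step 7).
   - DDQ (1,4-dioxane, 90 °C) would dehydrogenate F5 to chromone 12.

3. Step 1. Alkylation may not stay at O4: attack at O3, double alkylation, or copper-assisted addition of the neighbouring free hydroxyl to the alkyne may erode the yield. The fallback fixes the regiochemistry with a methyl ether that is removed nucleophilically; it sets out from chloride 2 and returns at chromene 4.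
   - Commercial acetovanillone F7, which has only the 4-hydroxyl free, would be alkylated with 2 (K2CO3, KI, CuI, acetone, 50 °C) to the propargyl ether F8.
   - Claisen rearrangement and cyclisation (PhNEt2, 180 °C) should give the 8-methoxychromene F9.
   - NaSEt (DMF, 110 °C) should cleave the aryl methyl ether by SN2 at the methyl group, which the tertiary chromene ether cannot undergo, giving phenol 4.

**Further compounds**

F1 | step 7 | N'-{1-[8-(methoxymethoxy)-2,2-dimethyl-2H-chromen-6-yl]ethylidene}-2,4,6-triisopropylbenzenesulfonohydrazide | CC(=NNS(=O)(=O)c1c(C(C)C)cc(C(C)C)cc1C(C)C)c1cc(OCOC)c2OC(C)(C)C=Cc2c1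
F2 | step 7 | {1-[8-(methoxymethoxy)-2,2-dimethyl-2H-chromen-6-yl]ethenyl}lithium | [Li]C(=C)c1cc(OCOC)c2OC(C)(C)C=Cc2c1
F3 | step 7 | 2-{1-hydroxy-2-[8-(methoxymethoxy)-2,2-dimethyl-2H-chromen-6-yl]prop-2-en-1-yl}-3,5-bis(methoxymethoxy)phenol (racemic) | C=C(C(O)c1c(O)cc(OCOC)cc1OCOC)c1cc(OCOC)c2OC(C)(C)C=Cc2c1
F4 | step 7 | 1-[2-hydroxy-4,6-bis(methoxymethoxy)phenyl]-2-[8-(methoxymethoxy)-2,2-dimethyl-2H-chromen-6-yl]prop-2-en-1-one | C=C(C(=O)c1c(O)cc(OCOC)cc1OCOC)c1cc(OCOC)c2OC(C)(C)C=Cc2c1
F5 | step 7 | 5,7-bis(methoxymethoxy)-3-[8-(methoxymethoxy)-2,2-dimethyl-2H-chromen-6-yl]chroman-4-one (racemic) | COCOc1cc(OCOC)c2c(c1)OCC(c1cc(OCOC)c3OC(C)(C)C=Cc3c1)C2=O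
F6 | step 8 | 5,7-bis(methoxymethoxy)-3-[8-(methoxymethoxy)-2,2-dimethyl-2H-chromen-6-yl]-4-oxochroman-3-yl acetate (racemic) | CC(=O)OC1(COc2cc(OCOC)cc(OCOC)c2C1=O)c1cc(OCOC)c2OC(C)(C)C=Cc2c1
F7 | step 1 | acetovanillone, 1-(4-hydroxy-3-methoxyphenyl)ethan-1-one | CC(=O)c1ccc(O)c(OC)c1
F8 | step 1 | 1-[3-methoxy-4-(2-methylbut-3-yn-2-yloxy)phenyl]ethan-1-one | CC(=O)c1ccc(OC(C)(C)C#C)c(OC)c1
F9 | step 1 | 1-(8-methoxy-2,2-dimethyl-2H-chromen-6-yl)ethan-1-one | CC(=O)c1cc(OC)c2OC(C)(C)C=Cc2c1
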